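**Plan**

- Retrosynthetic cuts: (a) the ring bond C2–C3 of the dihydropyranone, together with the two C–O bonds of a transient cyclic carbonate, which takes out CO2 and leaves an acyclic δ-hydroxy ynone; (b) the ynone C(=O)–C(sp) bond, to a Weinreb amide and (R)-pent-4-yn-2-ol; (c) the C5–C6 bond of the skipped diene, to a terminal alkyne and the allyl group of a 2-allyl-3-hydroxy acid (Alder-ene); (d) the C2–allyl bond and the carbinol C–H of that acid, back to a β-keto ester of (S)-2-methylbutanoic acid.
- Enabling feature: ring C3 is the central carbon of a β-tricarbonyl (lactone C2, enol C4, side-chain ketone C9), and C2 is a carbonic-acid-level carbon tied through O1 to the C6 carbinol. C3/C4 can therefore travel as the triple bond of an ynone, and C2, its carbonyl oxygen and the C4 oxygen can all come from one molecule of CO2.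
- Forward order: the stereotriad acid is made first; a ruthenium-catalysed Alder-ene coupling joins the chain and sets both alkenes; an acetylide adds the last five carbons; CO2 then closes first a temporary 1,3-dioxan-2-one ring and, by O-to-C carboxyl shift, the pyranone ring. No protecting groups are used; the acid travels as its carboxylate.
- Stereochemistry: the sec-butyl methyl centre is bought; the carbinol is set by Noyori hydrogenation (catalyst control); C2 of the acid is relayed from the carbinol (Fráter–Seebach, anti); ring C6 is bought in (R)-pent-4-yn-2-ol; the E-alkene comes from the β-hydride elimination of the Alder-ene step.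

Key step: step 8

Remark: the 3-acyl-4-hydroxypyranone is treated as the C4-enol tautomer drawn in the target; ring atoms are numbered O1, C2, C3, C4, C5, C6 and the open chain from the carboxyl carbon (C1) to C14.

**Route**

Step 1
Reactants: 1 (S)-2-methylbutanoic acid
Product: 4 ethyl (4S)-4-methyl-3-oxohexanoate, via acyl imidazolide 2 (not isolated), via acylmalonate half-ester 3 (not isolated)
Conditions: 1,1'-carbonyldiimidazole, THF, rt; then Mg(O2CCH2CO2Et)2, THF, rt to 40 °C; aq. HCl
Reagents that add atoms: magnesium bis(monoethyl malonate), [Mg+2].[O-]C(=O)CC(=O)OCC.[O-]C(=O)CC(=O)OCC; 1,1'-carbonyldiimidazole, O=C(n1ccnc1)n1ccnc1 (imidazolyl group of 2 only)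
Why: Masamune-type chain extension, in which the acyl imidazolide C-acylates the magnesium malonate half-ester under near-neutral conditions and the adduct decarboxylates on acidic work-up, the product being held as its C2 magnesium chelate so that the stereocentre next to the new ketone should not enolise.

Step 2
Reactants: 4 ethyl (4S)-4-methyl-3-oxohexanoate
Product: 5 ethyl (3S,4S)-3-hydroxy-4-methylhexanoate
Conditions: [RuCl(p-cymene)((R)-BINAP)]Cl (0.5 mol%), H2 (50 atm), EtOH, 50 °C
Reagents that add atoms: none
Why: Noyori hydrogenation of a β-keto ester, in which the ester-chelated ruthenium–(R)-BINAP hydride should choose the carbonyl face under catalyst control (the sense that gives (R)-3-hydroxybutanoates, here 3S by the change in priorities), the methyl/ethyl difference at C4 offering almost no substrate bias.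

Step 3
Reactants: 5 ethyl (3S,4S)-3-hydroxy-4-methylhexanoate
Product: 7 ethyl (2R,3R,4S)-3-hydroxy-4-methyl-2-(prop-2-en-1-yl)hexanoate, via dilithium alkoxide-enolate 6 (not isolated)
Conditions: LiN(i-Pr)2 (2.2 equiv), THF, −78 to −20 °C; allyl bromide, DMPU, −78 to 0 °C; aq. HCl
Reagents that add atoms: allyl bromide, C=CCBr; lithium diisopropylamide, [Li+].CC(C)[N-]C(C)C (lithium of 6 only)
Why: Fráter–Seebach alkylation, in which allyl bromide should approach the lithium-chelated alkoxide–enolate 6 on the face opposite the sec-butyl group of the chelate ring and so set C2 of the hexanoate anti to the C3 oxygen (2R).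

Step 4
Reactants: 7 ethyl (2R,3R,4S)-3-hydroxy-4-methyl-2-(prop-2-en-1-yl)hexanoate
Product: 8 (2R,3R,4S)-3-hydroxy-4-methyl-2-(prop-2-en-1-yl)hexanoic acid
Conditions: LiOH·H2O, THF/MeOH/H2O, rt; then 1 M HCl
Reagents that add atoms: lithium hydroxide, [Li+].[OH-]
Why: Saponification at ambient temperature should leave the α-centre and the aldol linkage intact, and it is done here because ester cleavage after the diene is in place would risk moving the β,γ-alkene into conjugation.

Step 5
Reactants: 9 pent-4-ynoic acid
Product: 11 N-methoxy-N-methylpent-4-ynamide, via acyl imidazolide 10 (not isolated)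
Conditions: 1,1'-carbonyldiimidazole, CH2Cl2, rt; then MeNHOMe·HCl, rt
Reagents that add atoms: N,O-dimethylhydroxylamine hydrochloride, CNOC.Cl; 1,1'-carbonyldiimidazole, O=C(n1ccnc1)n1ccnc1 (imidazolyl group of 10 only)
Why: Aminolysis of the acyl imidazolide gives the Weinreb amide, an acyl donor that later stops at the ketone stage and that leaves the terminal alkyne free for the coupling.

Step 6
Reactants: 8 (2R,3R,4S)-3-hydroxy-4-methyl-2-(prop-2-en-1-yl)hexanoic acid; 11 N-methoxy-N-methylpent-4-ynamide
Product: 12 (2R,3E)-2-[(1R,2S)-1-hydroxy-2-methylbutyl]-9-[methoxy(methyl)amino]-6-methylidene-9-oxonon-3-enoic acid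
Conditions: [CpRu(MeCN)3]PF6 (10 mol%), acetone, rt
Reagents that add atoms: none
Why: Ruthenium-catalysed alkene–alkyne coupling (formal Alder-ene reaction), in which oxidative cyclisation on cationic CpRu gives a ruthenacyclopentene and β-hydride elimination from the allylic CH2 followed by reductive elimination should give the branched 1,4-diene with the new E-alkene, the C2–H bond never being touched and the neutral conditions being expected to tolerate free OH and CO2H.

Step 7
Reactants: 12 (2R,3E)-2-[(1R,2S)-1-hydroxy-2-methylbutyl]-9-[methoxy(methyl)amino]-6-methylidene-9-oxonon-3-enoic acid; 13 (R)-pent-4-yn-2-ol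
Product: 15 (2R,3E,13R)-13-hydroxy-2-[(1R,2S)-1-hydroxy-2-methylbutyl]-6-methylidene-9-oxotetradec-3-en-10-ynoic acid, via dilithium acetylide-alkoxide 14 (not isolated)
Conditions: 13 (3.5 equiv), n-BuLi (7.0 equiv), THF, −78 to −20 °C; then 12, −78 to 0 °C; inverse quench into cold 0.5 M HCl
Reagents that add atoms: n-butyllithium, [Li]CCCC (lithium of 14 only)
Why: Weinreb ketone synthesis with an alkynyllithium, in which the first equivalents of acetylide only deprotonate CO2H and OH (the carboxylate then resists α-deprotonation, so C2 and the skipped diene should be safe) and the rest adds to the amide to give a chelated tetrahedral adduct that releases the ynone only in the acidic quench, where the liberated hydroxylamine is protonated before it can add to the ynone.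

Step 8
Reactants: 15 (2R,3E,13R)-13-hydroxy-2-[(1R,2S)-1-hydroxy-2-methylbutyl]-6-methylidene-9-oxotetradec-3-en-10-ynoic acid
Product: 18 (2R,3E)-9-[(6R)-4-hydroxy-6-methyl-2-oxo-5,6-dihydro-2H-pyran-3-yl]-2-[(1R,2S)-1-hydroxy-2-methylbutyl]-6-methylidene-9-oxonon-3-enoic acid, via carbonate half-ester 16 (not isolated), via cyclic enol carbonate 17 (not isolated)
Conditions: CO2 (1 atm, MeCN pre-saturated), DBU (3 equiv), DMAP (0.3 equiv), MeCN (0.02 M), rt to 40 °C; then 1 M HCl
Reagents that add atoms: carbon dioxide, O=C=O; DBU, C1CCC2=NCCCN2CC1 (counter-ion of 16 only)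
Why: Proposed new method: CO2 is captured by the C13 alkoxide as the carbonate half-ester 16, whose anionic oxygen can reach the ynone β-carbon in a 6-exo-dig oxa-Michael addition (the bare hydroxyl could only close a four-membered ring) to give the cyclic enol carbonate 17; DMAP then opens 17 at the carbonate carbonyl with the β-diketonate as leaving group, and the central carbon of that diketonate (ring C3) attacks the tethered alkoxycarbonylpyridinium in a 6-exo-trig C-acylation that forms the C2–C3 bond and closes the pyranone. The closest known reaction types are the carboxylative cyclisation of alkynols with CO2 to alkylidene cyclic carbonates, the Steglich-type O-to-C carboxyl shift of enol carbonates, the O-to-C acyl shift of 1,3-dione enol esters to 2-acyl-1,3-diones, and the base-induced rearrangement of CO2-derived alkylidene oxazolidinones to tetramic acids. No stereocentre is formed; the C13–O bond (ring C6–O1) is never broken, so the 6R configuration is carried over from 13. The step needs chemoselectivity (of the two hydroxyls and the carboxylate only the C13 carbonate has a 6-exo path to the alkyne, and carbonation elsewhere is reversible and unproductive), regioselectivity (attack at the β-carbon follows from ynone polarisation and ring size) and C- over O-acylation, which should be secured thermodynamically because only the C-acylated product is a tricarbonyl acid that DBU deprotonates irreversibly. The acid is present as its carboxylate, which an amidine cannot α-deprotonate, so the β,γ-alkene and C2 should survive.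

**Compound list**

1 | (S)-2-methylbutanoic acid | OC(=O)[C@@H](C)CC | starting material
2 | (2S)-1-(imidazol-1-yl)-2-methylbutan-1-one (formed in the flask) | O=C(n1ccnc1)[C@@H](C)CC | intermediate
3 | (4S)-2-(ethoxycarbonyl)-4-methyl-3-oxohexanoic acid (formed in the flask as its magnesium salt; C2 undefined and lost on decarboxylation) | CCOC(=O)C(C(=O)O)C(=O)[C@@H](C)CC | intermediate
4 | ethyl (4S)-4-methyl-3-oxohexanoate | CCOC(=O)CC(=O)[C@@H](C)CC | intermediate
5 | ethyl (3S,4S)-3-hydroxy-4-methylhexanoate | CCOC(=O)C[C@H](O)[C@@H](C)CC | intermediate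
6 | dilithium alkoxide–enolate of 5 (formed in the flask) | [Li+].[Li+].CCO/C([O-])=C/[C@H]([O-])[C@@H](C)CC | intermediate
7 | ethyl (2R,3R,4S)-3-hydroxy-4-methyl-2-(prop-2-en-1-yl)hexanoate | C=CC[C@@H](C(=O)OCC)[C@H](O)[C@@H](C)CC | intermediate
8 | (2R,3R,4S)-3-hydroxy-4-methyl-2-(prop-2-en-1-yl)hexanoic acid | C=CC[C@@H](C(=O)O)[C@H](O)[C@@H](C)CC | intermediate
9 | pent-4-ynoic acid | C#CCCC(=O)O | starting material
10 | 1-(imidazol-1-yl)pent-4-yn-1-one (formed in the flask) | C#CCCC(=O)n1ccnc1 | intermediate
11 | N-methoxy-N-methylpent-4-ynamide | C#CCCC(=O)N(C)OC | intermediate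
12 | (2R,3E)-2-[(1R,2S)-1-hydroxy-2-methylbutyl]-9-[methoxy(methyl)amino]-6-methylidene-9-oxonon-3-enoic acid | C=C(C/C=C/[C@@H](C(=O)O)[C@H](O)[C@@H](C)CC)CCC(=O)N(C)OC | intermediate
13 | (R)-pent-4-yn-2-ol | C#CC[C@@H](C)O | starting material
14 | dilithium acetylide–alkoxide of 13 (formed in the flask) | [Li+].[Li+].[C-]#CC[C@@H](C)[O-] | intermediate
15 | (2R,3E,13R)-13-hydroxy-2-[(1R,2S)-1-hydroxy-2-methylbutyl]-6-methylidene-9-oxotetradec-3-en-10-ynoic acid | C=C(C/C=C/[C@@H](C(=O)O)[C@H](O)[C@@H](C)CC)CCC(=O)C#CC[C@@H](C)O | intermediate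
16 | C13 carbonate half-ester of 15 as its bis(DBU-H) carboxylate/carbonate salt (formed in the flask) | C=C(C/C=C/[C@@H](C(=O)[O-])[C@H](O)[C@@H](C)CC)CCC(=O)C#CC[C@@H](C)OC(=O)[O-].C1CCC2=[NH+]CCCN2CC1.C1CCC2=[NH+]CCCN2CC1 | intermediate
17 | (2R,3E)-2-[(1R,2S)-1-hydroxy-2-methylbutyl]-6-methylidene-10-[(4Z,6R)-6-methyl-2-oxo-1,3-dioxan-4-ylidene]-9-oxodec-3-enoic acid (formed in the flask; the alkene geometry is that expected from anti addition and is of no consequence) | C=C(C/C=C/[C@@H](C(=O)O)[C@H](O)[C@@H](C)CC)CCC(=O)/C=C1\OC(=O)O[C@H](C)C1 | intermediate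
18 | (2R,3E)-9-[(6R)-4-hydroxy-6-methyl-2-oxo-5,6-dihydro-2H-pyran-3-yl]-2-[(1R,2S)-1-hydroxy-2-methylbutyl]-6-methylidene-9-oxonon-3-enoic acid (CNP0221901.1) | C=C(C/C=C/[C@@H](C(=O)O)[C@H](O)[C@@H](C)CC)CCC(=O)C1=C(O)C[C@@H](C)OC1=O | target

**Step count**

Total: 8 steps. Longest linear sequence: 7 steps (steps 1, 2, 3, 4, 6, 7, 8).

**Steps most likely to fail**

Step 8. The carbonate half-ester may fail to add to the ynone, or adventitious water may hydrolyse the enol carbonate and release CO2 faster than the O-to-C shift, so that no C2–C3 bond forms. The fallback uses known chemistry, sets out from 8 and 9 and returns to the route at 18. Acid 8 is esterified with 2-(trimethylsilyl)ethanol (EDC·HCl, DMAP, CH2Cl2) to the 2-(trimethylsilyl)ethyl ester F1. F1 and pent-4-ynoic acid 9 are joined under the conditions of step 6 to the diene mono-acid F2. F2 is condensed (N,N'-dicyclohexylcarbodiimide, DMAP, CH2Cl2) with (R)-4-hydroxy-6-methyl-5,6-dihydro-2H-pyran-2-one F3, itself obtained from commercial 4-hydroxy-6-methyl-2H-pyran-2-one by enantioselective hydrogenation with the Ru(OAc)2(BINAP) enantiomer that gives the 6R lactone. The first product is the 4-O-acyl enol ester F4, which on continued exposure to DMAP should undergo the well-precedented O-to-C acyl migration to the 3-acyl lactone ester F5. Fluoride (TASF, DMF) then removes the silylethyl group to give 18.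

Step 6. Coordination of the carboxylate/hydroxyl pair of 8 to the cationic ruthenium centre may slow turnover and let the linear regioisomer and alkyne self-coupling compete. The fallback sets out from 8 and returns at 12. Acid 8 is silylated with N,O-bis(trimethylsilyl)acetamide to the trimethylsilyl ester/trimethylsilyl ether F6. F6 is coupled with 11 under the same catalyst in dry acetone to the bis-silylated diene F7. Both silyl groups are shed on aqueous citric acid work-up, which returns 12.

Step 7. Aggregation of the dilithium carboxylate–alkoxide of 12 may keep the acetylide from the amide, or the liberated hydroxylamine may add to the ynone during the quench. The fallback avoids organolithium chemistry on the acid fragment; it sets out from 9 and 8 and returns at 15. Acid 9 is converted (EDC·HCl, DMAP, EtSH) into S-ethyl pent-4-ynethioate F8. F8 is coupled with 8 under the conditions of step 6 to the diene thioester acid F9. F9 is then joined to the terminal alkyne of 13 by palladium/copper-catalysed thioester–alkyne coupling (PdCl2(dppf), P(2-furyl)3, CuI, Et3N, DMF, 50 °C; Fukuyama-type ynone synthesis) to give 15.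

**Further compounds**

F1 | step 8 | 2-(trimethylsilyl)ethyl (2R,3R,4S)-3-hydroxy-4-methyl-2-(prop-2-en-1-yl)hexanoate | C=CC[C@@H](C(=O)OCC[Si](C)(C)C)[C@H](O)[C@@H](C)CC
F2 | step 8 | (6E,8R)-8-[(1R,2S)-1-hydroxy-2-methylbutyl]-4-methylidene-9-oxo-9-[2-(trimethylsilyl)ethoxy]non-6-enoic acid | C=C(C/C=C/[C@@H](C(=O)OCC[Si](C)(C)C)[C@H](O)[C@@H](C)CC)CCC(=O)O
F3 | step 8 | (R)-4-hydroxy-6-methyl-5,6-dihydro-2H-pyran-2-one | O=C1C=C(O)C[C@@H](C)O1
F4 | step 8 | 4-O-acyl enol ester of F3 with F2 | C=C(C/C=C/[C@@H](C(=O)OCC[Si](C)(C)C)[C@H](O)[C@@H](C)CC)CCC(=O)OC1=CC(=O)O[C@H](C)C1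
F5 | step 8 | 2-(trimethylsilyl)ethyl ester of 18 | C=C(C/C=C/[C@@H](C(=O)OCC[Si](C)(C)C)[C@H](O)[C@@H](C)CC)CCC(=O)C1=C(O)C[C@@H](C)OC1=O
F6 | step 6 | trimethylsilyl (2R,3R,4S)-4-methyl-2-(prop-2-en-1-yl)-3-[(trimethylsilyl)oxy]hexanoate | C=CC[C@@H](C(=O)O[Si](C)(C)C)[C@H](O[Si](C)(C)C)[C@@H](C)CC
F7 | step 6 | bis(trimethylsilyl) derivative (silyl ester and silyl ether) of 12 | C=C(C/C=C/[C@@H](C(=O)O[Si](C)(C)C)[C@H](O[Si](C)(C)C)[C@@H](C)CC)CCC(=O)N(C)OC
F8 | step 7 | S-ethyl pent-4-ynethioate | C#CCCC(=O)SCC
F9 | step 7 | (2R,3E)-9-(ethylsulfanyl)-2-[(1R,2S)-1-hydroxy-2-methylbutyl]-6-methylidene-9-oxonon-3-enoic acid | C=C(C/C=C/[C@@H](C(=O)O)[C@H](O)[C@@H](C)CC)CCC(=O)SCC
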